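(The earlier runs and the new flask are calculated with made-up constants; noise was put on by code.)

The gamma run, with 22 mM of D, reads E at 23.8% at 1.67 d and 23.8% at 2.50 d, so E reads flat there, within a scatter of 0.5 percentage points. So I guess that X is both the source of E and its eater, one X to one E, and that the eating ends with X.

epsilon run (percent of the X charged): time / h: E / % = 4.00: 2.6; 8.00: 5.7; 20.0: 14.6; 50.0: 29.8

beta run (percent of the X charged): time / d: E / % = 0.625: 7.5; 1.25: 19.9; 1.67: 25.4; 2.50: 32.0

gamma run (percent of the X charged): time / d: E / % = 0.333: 6.3; 0.833: 16.3; 1.67: 23.8; 2.50: 23.8

(readings scatter by 0.5 percentage points)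

| flask | X | D | remark | time |
|---|---|---|---|---|
| epsilon | 10 mM | 15 mM | run made earlier |  |
| beta | 10 mM | 10 mM | run made earlier |  |
| gamma | 10 mM | 22 mM | run made earlier |  |
| red | 10 mM | 15.0 mM | everything together in a closed stirred flask, run for 2.0 d | 2.0 d |
| amber | 10 mM | 15.0 mM (fed, over 1.60 d) | all but D at the start; D goes in evenly over 1.60 d, the run ends at 2.0 d | 2.0 d |
| grey | 10 mM (fed, over 1.60 d) | 15.0 mM | all but X at the start; X goes in evenly over 1.60 d, the run ends at 2.0 d | 2.0 d |
| teal | 10 mM | 15.0 mM | a single well-mixed tank run continuously and read at steady state, 2.0 d in it on average |  |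

- order of the set-ups by the amount of E at the outlet or at the end, in percent of the X put in, highest first (red / amber / grey / teal)
- amount of E at the outlet or at the end, in percent of the X put in, red
- amount of E at the outlet or at the end, in percent of the X put in, amber
- amount of E at the outlet or at the end, in percent of the X put in, grey
- amount of E at the outlet or at the end, in percent of the X put in, teal

I read the last row of each run, with D falling from gamma through epsilon to beta. On my guess, each eaten pair takes 2 parts of the X charged, and whatever is not E sits in such pairs. Gamma then gives 38.4% for what I call the kept share, E kept over E kept plus eaten pairs, a selectivity in the usual term. Epsilon gives 45.9% and beta 48.5%, both floors if E there is still rising. Across these three runs, all at 10 mM of X, the kept share reads higher as D falls.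

So I take the eating as fast and reckon with what it leaves free: E made while X is still there can be eaten, and E made later is out of its reach. Amber brings D in over 1.60 d, so its E comes late, and I put amber above red. Grey lets X in over the same 1.60 d, so fresh X meets E, and I put grey below red. Teal holds X at steady state, so I put teal last.

The forecast differs. It gives red > teal > amber > grey, with red 29.2%, amber 23%, grey 18% and teal 24%, and it says “excess D seems to cost E, through a loss or a stall”.

The flasks give amber > red > grey > teal: red 28.9%, amber 48.2%, grey 10.1%, teal 4.82%.

    X → Q (k = 0.00150 min⁻¹)
    X + E → J (k = 2.20 M⁻¹ min⁻¹)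
    E → G (k = 6.60 × 10⁻⁶ min⁻¹)
    D + Q → E (k = 0.130 M⁻¹ min⁻¹)

J is the eaten pair, and its percentage counts 2 parts of X for each pair. Amber at 2.00 d holds E 48.2% and J 40.8%, so its kept share is 70.3%, above the 38.4% of gamma. The forecast's amber stands 25 points below the flask. The neighbour is amber with 6.0 mM of D, read at 2.00 d. The same sum on its E 27.6% and J 26.7% gives 67.4%. Its E is lower than amber's, and in that neighbour Q holds 45.6% of the X charged, more than E or J.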